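**Assumption (reading of the target and sourcing):** Atom numbers follow drimane numbering (C1–C10 decalin, C11 = OCH2 on C9, C12 = CH3 on C8). The SMILES is read as 5α-H, 10β-CH3 and 9β-H with C11 on the α-face, i.e. the 9-epimer of the drimenol series. (R)-(−)-Carvone, acrylonitrile, isofraxidin and tributyl(iodomethyl)stannane are taken as commercial.

## Retrosynthetic overview

- The C11–O aryl ether is cut to isofraxidin and the 9βH-drim-7-en-11-ol 12 (Mitsunobu), with the C3 ketone carried as a dioxolane.
- The C9–C11 bond and the C7=C8 alkene come from a Wittig–Still [2,3] shift of the 7α-allylic alcohol 10, itself made by Wharton transposition of a 7α,8α-epoxy-9-ketone; the oxirane is a temporary ring that is not in the target.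
- Ring A is closed by a [3+3] annulation of acrylonitrile (C1–C2–C3) onto ring B in one flask: C10–C1 by conjugate addition, then C3–C4 by hydrogen-atom-transfer radical closure onto the nitrile.
- Enabling feature: in the carvone-derived ring B the enolisable methine C10 (α to the C9 carbonyl) and the isopropenyl carbon C4 both sit on C5, 1,3 to each other. H• transfer to the isopropenyl CH2 gives the second C4 methyl and the C4 radical.
- Ring order: ring B is the ring of (R)-carvone (its stereocentre becomes C5), then the oxirane, then ring A (key step); the coumarin is attached last.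

Key step: step 3

## Route

Step 1
Reactants: 1 (R)-(−)-carvone
Product: 2 (5R)-2,6-dimethyl-5-(prop-1-en-2-yl)cyclohex-2-en-1-one (6-methylcarvone, mixture of C6 epimers)
Conditions: LDA, THF, −78 °C; MeI, −78 → 0 °C
Reagents that add atoms: iodomethane, CI
Why: Kinetic deprotonation at the cross-conjugated α′-carbon (carvone C6, later C10) and enolate C-methylation; the new centre should form as an epimer mixture, which does not matter because it is enolised again in step 3.

Step 2
Reactants: 2 6-methylcarvone
Product: 3 1,3-dimethyl-4-(prop-1-en-2-yl)-7-oxabicyclo[4.1.0]heptan-2-one with the oxirane trans to the isopropenyl group (7α,8α in drimane numbering, mixture of C10 epimers)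
Conditions: 30% aq. H2O2, NaOH (cat.), MeOH, 0 °C
Reagents that add atoms: hydrogen peroxide, OO
Why: Weitz–Scheffer nucleophilic epoxidation, in which hydroperoxide should add axially to the enone β-carbon on the face of the C5 hydrogen (chair-like transition state with equatorial isopropenyl), giving the oxirane trans to isopropenyl as for carvone itself.

Step 3
Reactants: 3 epoxy ketone; 4 acrylonitrile
Product: 7 7α,8α-epoxy-11-nor-5α-drimane-3,9-dione, via cyanoethyl ketone 5 (not isolated), via cyclic ketimine 6 (not isolated)
Conditions: t-BuOK (0.2 equiv), t-BuOH/THF, 0 °C → rt; AcOH, volatiles stripped; Fe(acac)3 (30 mol%), PhSiH3, EtOH, 60 °C; aq. AcOH/THF, rt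
Reagents that add atoms: water, O
Why: tert-Butoxide-catalysed conjugate addition (cyanoethylation) of C10, the only enolisable position of 3, to acrylonitrile should form C10–C1; the isopropenyl group on C5 is pushed pseudo-axial by A(1,2) strain with the enolate methyl and shields the β-face, so the chain enters trans to it and sets the C10 quaternary centre. In the same flask the iron hydride from Fe(acac)3/PhSiH3 should transfer H• to the terminal CH2 of the isopropenyl group, creating the second C4 methyl and the tertiary C4 radical, which closes ring A by 6-exo-dig attack on the nitrile carbon C3; reduction and protonation of the iminyl radical give ketimine 6, which aqueous acid hydrolyses to the C3 ketone. The closest known reaction types are the base-catalysed cyanoethylation of α-branched cyclohexanones and the iron-hydride HAT cyclisation of alkenyl nitriles to α-quaternary cyclic ketones. Ring A is therefore closed by an intermolecular polar C–C bond followed by a radical 6-exo-dig closure, and because the C10 chain and the C4 radical are trans on ring B only the trans-decalin can form, with C5 being the untouched carvone stereocentre. The selectivity needed is secured by the oxirane: with the enone gone, the cyanoethyl carbanion cannot undergo a second, bicyclo[2.2.2]-forming Michael addition, and no conjugated alkene competes for the hydride or the radical. Excess acrylonitrile is stripped before the radical stage so that the C4 radical meets no intermolecular acceptor.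

Step 4
Reactants: 7 epoxy dione
Product: 8 3,3-(ethylenedioxy)-7α,8α-epoxy-11-nor-5α-driman-9-one
Conditions: (TMSOCH2)2, TMSOTf (5 mol%), CH2Cl2, −78 → −20 °C
Reagents that add atoms: 1,2-bis(trimethylsilyloxy)ethane, C[Si](C)(C)OCCO[Si](C)(C)C
Why: Noyori ketalisation should take only the C3 ketone, because the C9 ketone lies between the quaternary C10 and the quaternary oxirane carbon C8, and the aprotic low-temperature conditions spare the oxirane.

Step 5
Reactants: 8 epoxy ketone ketal
Product: 10 3,3-(ethylenedioxy)-11-nor-5α-drim-8-en-7α-ol, via epoxy hydrazone 9 (not isolated)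
Conditions: N2H4·H2O, AcOH (0.5 equiv), MeOH, 0 °C → rt
Reagents that add atoms: none
Why: Wharton transposition, in which the C9 hydrazone opens the oxirane at C8 and loses N2 to give the C8=C9 alkene while the C7–O bond is untouched, so the alcohol should be 7α (pseudo-axial).

Step 6
Reactants: 10 allylic alcohol
Product: 11 3,3-(ethylenedioxy)-7α-[(tributylstannyl)methoxy]-11-nor-5α-drim-8-ene
Conditions: KH, Bu3SnCH2I, 18-crown-6 (cat.), THF, 0 °C → rt
Reagents that add atoms: tributyl(iodomethyl)stannane, CCCC[Sn](CCCC)(CCCC)CI
Why: Williamson etherification of the potassium alkoxide with the primary iodide; no stereocentre is touched.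

Step 7
Reactants: 11 stannylmethyl ether
Product: 12 3,3-(ethylenedioxy)-9βH-drim-7-en-11-ol (CH2OH on the α-face of C9)
Conditions: n-BuLi, THF, −78 → −20 °C; H2O
Reagents that add atoms: none
Why: Wittig–Still [2,3]-sigmatropic rearrangement, in which tin–lithium exchange gives the α-alkoxy carbanion that should add suprafacially to C9 on the α-face carrying the pseudo-axial C7–O bond (anti to the C10 methyl), setting C9 and moving the alkene to C7=C8.

Step 8
Reactants: 12 homoallylic alcohol; 13 isofraxidin (7-hydroxy-6,8-dimethoxycoumarin)
Product: 14 7-{[3,3-(ethylenedioxy)-9βH-drim-7-en-11-yl]oxy}-6,8-dimethoxycoumarin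
Conditions: PPh3, DIAD, THF, 0 °C → rt
Reagents that add atoms: none
Why: Mitsunobu etherification of a primary alcohol by an acidic 7-hydroxycoumarin; no stereocentre is involved and the neutral conditions avoid E2 loss of the allylic C9–H.

Step 9
Reactants: 14 aryl ether ketal
Product: 15 7-[(3-oxo-9βH-drim-7-en-11-yl)oxy]-6,8-dimethoxycoumarin (target)
Conditions: TsOH·H2O (10 mol%), acetone/H2O 10:1, rt
Reagents that add atoms: water, O
Why: Acid-catalysed hydrolysis (transketalisation to acetone) of the dioxolane under mild conditions that should leave the trisubstituted alkene, the aryl ether and the lactone untouched.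

## Compound list

1 | (R)-(−)-carvone | CC1=CC[C@H](CC1=O)C(C)=C | starting material
2 | (5R)-2,6-dimethyl-5-(prop-1-en-2-yl)cyclohex-2-en-1-one (6-methylcarvone, C6 epimers) | CC1=CC[C@@H](C(C)=C)C(C)C1=O | intermediate
3 | 1,3-dimethyl-4-(prop-1-en-2-yl)-7-oxabicyclo[4.1.0]heptan-2-one, oxirane trans to isopropenyl, C3 epimers | O=C1C(C)[C@H](C(C)=C)C[C@H]2O[C@@]12C | intermediate
4 | acrylonitrile | C=CC#N | starting material
5 | cyanoethyl ketone: 3-[7α,8α-epoxy ketone of 3 bearing 10β-CH3]propanenitrile, chain trans to isopropenyl | N#CCC[C@]1(C)C(=O)[C@]2(C)O[C@@H]2C[C@H]1C(C)=C | intermediate (not isolated)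
6 | cyclic ketimine: 7α,8α-epoxy-3-imino-11-nor-5α-driman-9-one | N=C1CC[C@]2(C)C(=O)[C@]3(C)O[C@@H]3C[C@H]2C1(C)C | intermediate (not isolated)
7 | 7α,8α-epoxy-11-nor-5α-drimane-3,9-dione | O=C1CC[C@]2(C)C(=O)[C@]3(C)O[C@@H]3C[C@H]2C1(C)C | intermediate
8 | 3,3-(ethylenedioxy)-7α,8α-epoxy-11-nor-5α-driman-9-one | C1COC2(O1)CC[C@]3(C)C(=O)[C@]4(C)O[C@@H]4C[C@H]3C2(C)C | intermediate
9 | C9 hydrazone of 8 | C1COC2(O1)CC[C@]3(C)C(=NN)[C@]4(C)O[C@@H]4C[C@H]3C2(C)C | intermediate (not isolated)
10 | 3,3-(ethylenedioxy)-11-nor-5α-drim-8-en-7α-ol | C1COC2(O1)CC[C@]3(C)C=C(C)[C@H](O)C[C@H]3C2(C)C | intermediate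
11 | 3,3-(ethylenedioxy)-7α-[(tributylstannyl)methoxy]-11-nor-5α-drim-8-ene | C1COC2(O1)CC[C@]3(C)C=C(C)[C@H](OC[Sn](CCCC)(CCCC)CCCC)C[C@H]3C2(C)C | intermediate
12 | 3,3-(ethylenedioxy)-9βH-drim-7-en-11-ol | OC[C@@H]1C(C)=CC[C@H]2C(C)(C)C3(OCCO3)CC[C@]12C | intermediate
13 | isofraxidin (7-hydroxy-6,8-dimethoxycoumarin) | COc1cc2ccc(=O)oc2c(OC)c1O | starting material
14 | 7-{[3,3-(ethylenedioxy)-9βH-drim-7-en-11-yl]oxy}-6,8-dimethoxycoumarin | COc1cc2ccc(=O)oc2c(OC)c1OC[C@@H]1C(C)=CC[C@H]2C(C)(C)C3(OCCO3)CC[C@]12C | intermediate
15 | 7-[(3-oxo-9βH-drim-7-en-11-yl)oxy]-6,8-dimethoxycoumarin | COc1cc2ccc(=O)oc2c(OC)c1OC[C@@H]1C(C)=CC[C@H]2C(C)(C)C(=O)CC[C@]12C | target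

## Step count and risks

Total step count: 9. Longest linear sequence: 9 steps from (R)-carvone.

Steps most likely to fail:

1. Step 3. The 6-exo-dig addition of the C4 radical to the nitrile is slow, so reduction of the radical to an isopropyl group or alkene isomerisation may win; the conjugate addition may also stall or lose facial control at C10. Fallback, setting out from 3 and returning at 7: the two bonds are made separately with a carbonyl acceptor. LDA and allyl bromide should give the C10-allyl epoxy ketone F1 with allyl trans to isopropenyl. Aldehyde-selective, nitrite-modified Wacker oxidation of the monosubstituted alkene should give the aldehyde F2. Iron-hydride HAT cyclisation of the tertiary radical onto the aldehyde carbonyl (the type known for alkene-tethered ketones) should give the 3-hydroxy epoxy ketone F3, and Dess–Martin oxidation leads back to 7.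

2. Step 5. Hydrazone formation at C9, which lies between two quaternary carbons, may be too slow, and hydrazine may instead open the oxirane at C7. Fallback, setting out from 8 and returning at 10: DIBAL-H reduction of the C9 ketone at −78 °C should give the epoxy alcohol F4 (either C9 epimer serves). Mesylation gives the epoxy mesylate F5, and reductive elimination with sodium naphthalenide should open the oxirane to the 7α-allylic alcohol 10.

3. Step 7. After tin–lithium exchange the carbanion may undergo the [1,2]-shift or be protonated before it reaches the hindered C9 next to the quaternary C10. Fallback, setting out from 10 and returning at 12: heating 10 with N,N-dimethylformamide dimethyl acetal (Büchi [2,3]-rearrangement) should deliver the one-carbon unit suprafacially to the α-face of C9 as the β,γ-unsaturated dimethylamide F6. Lithium triethylborohydride should then reduce the amide to the primary alcohol 12.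

## Further compounds

F1 | step 3 | C10-allyl epoxy ketone (allyl trans to isopropenyl) | C=CC[C@]1(C)C(=O)[C@]2(C)O[C@@H]2C[C@H]1C(C)=C
F2 | step 3 | 3-(epoxy ketone)propanal, aldehyde analogue of 5 | O=CCC[C@]1(C)C(=O)[C@]2(C)O[C@@H]2C[C@H]1C(C)=C
F3 | step 3 | 7α,8α-epoxy-3-hydroxy-11-nor-5α-driman-9-one (C3 epimers) | OC1CC[C@]2(C)C(=O)[C@]3(C)O[C@@H]3C[C@H]2C1(C)C
F4 | step 5 | 3,3-(ethylenedioxy)-7α,8α-epoxy-11-nor-5α-driman-9-ol (C9 epimers) | C1COC2(O1)CC[C@]3(C)C(O)[C@]4(C)O[C@@H]4C[C@H]3C2(C)C
F5 | step 5 | 9-methanesulfonate of F4 | C1COC2(O1)CC[C@]3(C)C(OS(C)(=O)=O)[C@]4(C)O[C@@H]4C[C@H]3C2(C)C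
F6 | step 7 | 3,3-(ethylenedioxy)-N,N-dimethyl-9βH-drim-7-en-11-amide | CN(C)C(=O)[C@@H]1C(C)=CC[C@H]2C(C)(C)C3(OCCO3)CC[C@]12C
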